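The route rests on the C1–C5 bond of the cyclopentane (ring C1–C5), the most congested bond of the core: it joins quaternary C1 to the C5 methine beside the fully substituted carbinol C4. The key step exploits the fact that ring-opened (S)-terpinen-4-ol already carries C15, C1–C6 and the isopropyl group in one chain, with C4 configured. Anodic oxidation of a C5=C6 methyl enol ether reverses the polarity of C5, C1 of a trisubstituted allylsilane attacks, and one operation closes the five-membered ring, sets C1 and C5 and leaves a C6 acetal and a C9=C10 vinyl group for the seven-membered ring. The precursor is this open chain, with O4 as its triethylsilyl ether.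

Key step: step 7

Remark (numbering): the five-membered ring is C1 (quaternary, bearing methyl C15), C2, C3, C4 (tertiary carbinol with the isopropyl group) and C5 (ring-fusion CH); the seven-membered ring continues with C6 (vanillate carbinol), C7, C8 (bearing methylene C14), C9 (free carbinol) and C10; α is the face of H5, β the face of C15.

Assumption: (S)-(+)-terpinen-4-ol is bought in high enantiomeric purity; its S centre and the (4R) centre of 14–31 are the same spatial arrangement (only the priorities change).

Remark (geometry): the C5=C6 and C1=C10 double bonds of 14 form as mixtures of geometric isomers (E,E is drawn); both labels vanish in step 7, where C6 becomes an acetal carbon and C10 a vinyl CH, so the mixture is used as such.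

Step 1
Reactants: 1 (S)-terpinen-4-ol
Product: 2 (S)-triethyl{[4-methyl-1-(propan-2-yl)cyclohex-3-en-1-yl]oxy}silane
Conditions: TESOTf, 2,6-lutidine, CH2Cl2, 0 °C → rt
Reagents that add atoms: triethylsilyl trifluoromethanesulfonate, CC[Si](CC)(CC)OS(=O)(=O)C(F)(F)F
Why: O-silylation with a silyl triflate and a hindered pyridine base works even on a tertiary alcohol, and the C4 stereocentre is not involved.

Step 2
Reactants: 2 triethylsilyl ether of terpinen-4-ol
Product: 3 (3S)-6-oxo-3-(propan-2-yl)-3-[(triethylsilyl)oxy]heptanal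
Conditions: O3, CH2Cl2, −78 °C; then PPh3, −78 °C → rt
Reagents that add atoms: ozone, [O-][O+]=O
Why: Ozonolysis with reductive phosphine work-up cleaves the only C=C bond to the C1 methyl ketone and the C6 aldehyde without touching the silyl ether or C4.

Step 3
Reactants: 3 keto aldehyde
Product: 5 (5S)-7,7-dimethoxy-5-(propan-2-yl)-5-[(triethylsilyl)oxy]heptan-2-ol as a mixture of C2 epimers, via keto acetal 4 (not isolated)
Conditions: CeCl3·7H2O, HC(OMe)3, MeOH, rt; then NaBH4, 0 °C
Reagents that add atoms: trimethyl orthoformate, COC(OC)OC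
Why: Cerium trichloride-mediated acetalisation in methanol (Luche conditions) is selective for the aldehyde over the methyl ketone, and borohydride then reduces the ketone in the same flask, so that no enolisable ketone, which would be silylated and add to the oxocarbenium ion, is present in step 4; the new carbinol centre is transient and uncontrolled.

Step 4
Reactants: 5 hydroxy acetal
Product: 7 (5R,6E)-7-methoxy-5-(propan-2-yl)-5-[(triethylsilyl)oxy]hept-6-en-2-ol as a mixture of C2 epimers, via trimethylsilyl ether 6 (not isolated)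
Conditions: TMSOTf, iPr2NEt, CH2Cl2, −20 → 0 °C; then K2CO3, MeOH, 0 °C
Reagents that add atoms: none
Why: Silyl triflate/amine-induced loss of methanol from the dimethyl acetal (ionisation to the oxocarbenium ion, then deprotonation at C5) gives the methyl enol ether, mainly E beside quaternary C4, while the alcohol is masked in situ as its trimethylsilyl ether, which basic methanol then cleaves without touching the tertiary triethylsilyl ether.

Step 5
Reactants: 7 hydroxy enol ether
Product: 8 (5R,6E)-7-methoxy-5-(propan-2-yl)-5-[(triethylsilyl)oxy]hept-6-en-2-one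
Conditions: (C3H7)4N[RuO4] (cat.), NMO, 4 Å MS, CH2Cl2, rt
Reagents that add atoms: none
Why: Ley–Griffith oxidation is neutral and returns the methyl ketone without harming the acid-labile enol ether or the silyl ether.

Step 6
Reactants: 8 keto enol ether; 9 methyltriphenylphosphonium bromide; 10 (iodomethyl)trimethylsilane
Product: 14 triethyl{[(1E,3R,6E)-1-methoxy-6-methyl-3-(propan-2-yl)-8-(trimethylsilyl)octa-1,6-dien-3-yl]oxy}silane, via methylenetriphenylphosphorane 11 (not isolated), via phosphonium iodide 12 (not isolated), via silylethylidene ylide 13 (not isolated)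
Conditions: 9, n-BuLi, THF, 0 °C; 10, rt; n-BuLi, −78 → 0 °C; then 8, −78 °C → rt
Reagents that add atoms: none
Why: Wittig olefination with the non-stabilised β-silyl ylide, built in the same flask by alkylation of methylenetriphenylphosphorane with 10 and deprotonation, turns the ketone into the trisubstituted allylsilane under basic conditions that the enol ether tolerates; the C1=C10 geometry is not controlled and need not be.

Step 7
Reactants: 14 enol ether–allylsilane
Product: 15 triethyl{[(1R,2R,3R)-2-(dimethoxymethyl)-3-ethenyl-3-methyl-1-(propan-2-yl)cyclopentyl]oxy}silane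
Conditions: RVC anode, Pt cathode, undivided cell, constant current (about 2.2 F/mol), 0.1 M LiClO4, MeOH/THF 1:4, 2,6-lutidine, rt
Reagents that add atoms: methanol, CO
Why: Removal of one electron from the enol ether gives a radical cation whose C5 is attacked by C1 of the allylsilane, the β-silyl cation at C10 gives up silicon to methanol to leave the vinyl group, and the C6 radical is oxidised again and trapped by methanol as the dimethyl acetal (initial oxidation of the allylsilane would lead to the same cyclised cation). This is an intramolecular anodic olefin coupling of an enol ether with an allylsilane, a known reaction type that also delivers five-membered rings and quaternary carbons. The cyclopentane closes by C1–C5 bond formation in a 5-exo-trig mode with respect to both the C5=C6 and the C1=C10 double bond. C5 is controlled by C4: in the chair-like transition state the branched isopropyl group lies pseudo-equatorial, which places C6 trans to it and cis to the silyloxy group. C1 is controlled by the size difference of its exocyclic groups: the C10H–CH2SiMe3 arm turns away from the C6 end of the enol ether, so that the vinyl group ends trans and C15 cis to C6. The step needs attack at C1 and not C10 and coupling ahead of solvent capture: silicon directs the attack so that positive charge develops β to it, the five-membered closure outruns methanol addition, and 2,6-lutidine keeps the medium from hydrolysing the enol ether or the acetal.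

Step 8
Reactants: 15 vinyl acetal
Product: 16 2-[(1R,2R,3R)-2-(dimethoxymethyl)-1-methyl-3-(propan-2-yl)-3-[(triethylsilyl)oxy]cyclopentyl]ethan-1-ol
Conditions: 9-BBN, THF, rt → 50 °C; then NaOH, H2O2, 0 °C → rt
Reagents that add atoms: hydrogen peroxide, OO
Why: Hydroboration of the monosubstituted vinyl group with bulky 9-BBN places boron on terminal C9 and alkaline peroxide oxidation gives the primary alcohol; no stereocentre forms and the basic work-up keeps the hydroxy acetal from cyclising.

Step 9
Reactants: 16 primary alcohol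
Product: 17 2-[(1R,2R,3R)-2-(dimethoxymethyl)-1-methyl-3-(propan-2-yl)-3-[(triethylsilyl)oxy]cyclopentyl]acetaldehyde
Conditions: (C3H7)4N[RuO4] (cat.), NMO, 4 Å MS, CH2Cl2, rt
Reagents that add atoms: none
Why: Ley–Griffith oxidation stops at the aldehyde under neutral anhydrous conditions that leave the acetal and the silyl ether intact.

Step 10
Reactants: 17 C9 aldehyde; 18 2-bromoallyltrimethylsilane
Product: 20 1-[(1R,2R,3R)-2-(dimethoxymethyl)-1-methyl-3-(propan-2-yl)-3-[(triethylsilyl)oxy]cyclopentyl]-3-[(trimethylsilyl)methyl]but-3-en-2-ol as a mixture of C9 epimers, via vinyllithium 19 (not isolated)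
Conditions: 18, t-BuLi (2 equiv), Et2O, −78 °C; then 17, −78 °C
Reagents that add atoms: none
Why: Bromine–lithium exchange gives the 2-lithioallylsilane, whose 1,2-addition to the aldehyde attaches C8 with its allylsilane unit (future C7 and C14); the remote quaternary C1 gives no useful induction at C9, which is therefore set in steps 11 and 12.

Step 11
Reactants: 20 allylic alcohols
Product: 21 1-[(1R,2R,3R)-2-(dimethoxymethyl)-1-methyl-3-(propan-2-yl)-3-[(triethylsilyl)oxy]cyclopentyl]-3-[(trimethylsilyl)methyl]but-3-en-2-one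
Conditions: (C3H7)4N[RuO4] (cat.), NMO, 4 Å MS, CH2Cl2, rt
Reagents that add atoms: none
Why: Oxidation of the allylic alcohol converges both C9 epimers on one α-(silylmethyl) enone.

Step 12
Reactants: 21 enone
Product: 22 (2S)-1-[(1R,2R,3R)-2-(dimethoxymethyl)-1-methyl-3-(propan-2-yl)-3-[(triethylsilyl)oxy]cyclopentyl]-3-[(trimethylsilyl)methyl]but-3-en-2-ol (9S, 9α-OH)
Conditions: (R)-Me-CBS oxazaborolidine, C18H20BNO (0.2 equiv), catecholborane, toluene, −78 °C
Reagents that add atoms: none
Why: Corey–Bakshi–Shibata reduction under reagent control, in which the 1,1-disubstituted alkenyl group acts as the large and the C10 methylene as the small substituent, so the (R)-catalyst should give the (9S) alcohol, while catecholborane at low temperature avoids hydroboration of the alkene.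

Step 13
Reactants: 22 (9S) allylic alcohol
Product: 23 tert-butyldimethylsilyl ether of 22
Conditions: TBSCl, imidazole, DMAP (cat.), DMF, rt → 40 °C
Reagents that add atoms: tert-butyldimethylsilyl chloride, CC(C)(C)[Si](C)(C)Cl
Why: Silylation with silyl chloride/imidazole, which does not activate the acetal, blocks O9 so that O6 will be the only free hydroxyl at the acylation and no hydroxy acetal can cyclise in step 14.

Step 14
Reactants: 23 silyl-protected acetal
Product: 24 (1R,2R,5R)-2-{(2S)-2-[(tert-butyldimethylsilyl)oxy]-3-[(trimethylsilyl)methyl]but-3-en-1-yl}-2-methyl-5-(propan-2-yl)-5-[(triethylsilyl)oxy]cyclopentane-1-carbaldehyde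
Conditions: PPTS (cat.), acetone/H2O 10:1, 40 °C
Reagents that add atoms: water, O
Why: Mild acid-catalysed acetal hydrolysis frees the C6 aldehyde; a weak acid is chosen because a stronger one would protodesilylate the allylsilane or cleave the silyl ethers, and C5, flanked by two fully substituted carbons, should not epimerise.

Step 15
Reactants: 24 aldehyde allylsilane
Product: 25 (3R,3aS,4S,7S,8aR)-7-[(tert-butyldimethylsilyl)oxy]-8a-methyl-6-methylidene-3-(propan-2-yl)-3-[(triethylsilyl)oxy]decahydroazulen-4-ol (6α-OH, 9α-OTBS, 4β-OTES)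
Conditions: BF3·OEt2, CH2Cl2, −78 °C; then aqueous NaHCO3
Reagents that add atoms: none
Why: Intramolecular Hosomi–Sakurai reaction in which the CH2 terminus of the allylsilane attacks the activated aldehyde to form C6–C7 and the seven-membered ring while silicon leaves to give the C8=C14 methylene; C6 should come out 6α-OH because the tether forces attack from the C1 side with the complexed oxygen in the open sector between H5 and C4 and H6 between C1 and C4.

Step 16
Reactants: 26 vanillic acid
Product: 28 4-[(tert-butyldimethylsilyl)oxy]-3-methoxybenzoic acid, via silyl ester 27 (not isolated)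
Conditions: TBSCl (2.5 equiv), imidazole, DMF, rt; then AcOH/THF/H2O, rt
Reagents that add atoms: tert-butyldimethylsilyl chloride, CC(C)(C)[Si](C)(C)Cl
Why: Both acidic hydroxyls are silylated and the far more labile silyl ester is then hydrolysed selectively, which leaves the phenol masked so that it cannot compete in the acylation.

Step 17
Reactants: 25 bicyclic alcohol; 28 O-silyl vanillic acid
Product: 30 (3R,3aS,4S,7S,8aR)-7-[(tert-butyldimethylsilyl)oxy]-8a-methyl-6-methylidene-3-(propan-2-yl)-3-[(triethylsilyl)oxy]decahydroazulen-4-yl 4-[(tert-butyldimethylsilyl)oxy]-3-methoxybenzoate, via mixed anhydride 29 (not isolated)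
Conditions: 28, 2,4,6-Cl3C6H2COCl, Et3N, THF, rt; then 25, DMAP, toluene, 60 °C
Reagents that add atoms: none
Why: Yamaguchi esterification through the mixed anhydride and an acylpyridinium ion acylates the hindered secondary C6–OH, the only free hydroxyl, with retention at C6.

Step 18
Reactants: 30 fully silylated ester
Product: 31 (3R,3aS,4S,7S,8aR)-3,7-dihydroxy-8a-methyl-6-methylidene-3-(propan-2-yl)decahydroazulen-4-yl 4-hydroxy-3-methoxybenzoate (target)
Conditions: TBAF, AcOH (1:1), THF, 0 → 40 °C
Reagents that add atoms: none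
Why: Fluoride cleaves the aryl, secondary and tertiary silyl ethers in one operation, and buffering with acetic acid protects the vanillate ester and the allylic alcohol from base.

Compound list
1 | (S)-(+)-terpinen-4-ol, (1S)-4-methyl-1-(propan-2-yl)cyclohex-3-en-1-ol | C1C=C(C)CC[C@@]1(O)C(C)C | starting material
2 | (S)-triethyl{[4-methyl-1-(propan-2-yl)cyclohex-3-en-1-yl]oxy}silane | C1C=C(C)CC[C@@]1(O[Si](CC)(CC)CC)C(C)C | intermediate
3 | (3S)-6-oxo-3-(propan-2-yl)-3-[(triethylsilyl)oxy]heptanal | CC(=O)CC[C@@](CC=O)(O[Si](CC)(CC)CC)C(C)C | intermediate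
4 | (5S)-7,7-dimethoxy-5-(propan-2-yl)-5-[(triethylsilyl)oxy]heptan-2-one | CC(=O)CC[C@@](CC(OC)OC)(O[Si](CC)(CC)CC)C(C)C | intermediate (not isolated)
5 | (5S)-7,7-dimethoxy-5-(propan-2-yl)-5-[(triethylsilyl)oxy]heptan-2-ol, C2 epimers | CC(O)CC[C@@](CC(OC)OC)(O[Si](CC)(CC)CC)C(C)C | intermediate
6 | trimethylsilyl ether of 7, C2 epimers | CC(O[Si](C)(C)C)CC[C@@](/C=C/OC)(O[Si](CC)(CC)CC)C(C)C | intermediate (not isolated)
7 | (5R,6E)-7-methoxy-5-(propan-2-yl)-5-[(triethylsilyl)oxy]hept-6-en-2-ol, C2 epimers | CC(O)CC[C@@](/C=C/OC)(O[Si](CC)(CC)CC)C(C)C | intermediate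
8 | (5R,6E)-7-methoxy-5-(propan-2-yl)-5-[(triethylsilyl)oxy]hept-6-en-2-one | CC(=O)CC[C@@](/C=C/OC)(O[Si](CC)(CC)CC)C(C)C | intermediate
9 | methyltriphenylphosphonium bromide | C[P+](c1ccccc1)(c1ccccc1)c1ccccc1.[Br-] | starting material
10 | (iodomethyl)trimethylsilane | C[Si](C)(C)CI | starting material
11 | methylenetriphenylphosphorane | C=P(c1ccccc1)(c1ccccc1)c1ccccc1 | intermediate (not isolated)
12 | triphenyl[2-(trimethylsilyl)ethyl]phosphonium iodide | C[Si](C)(C)CC[P+](c1ccccc1)(c1ccccc1)c1ccccc1.[I-] | intermediate (not isolated)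
13 | triphenyl[2-(trimethylsilyl)ethylidene]phosphorane | C[Si](C)(C)CC=P(c1ccccc1)(c1ccccc1)c1ccccc1 | intermediate (not isolated)
14 | triethyl{[(1E,3R,6E)-1-methoxy-6-methyl-3-(propan-2-yl)-8-(trimethylsilyl)octa-1,6-dien-3-yl]oxy}silane (key-step precursor) | C[Si](C)(C)C/C=C(\C)CC[C@@](/C=C/OC)(O[Si](CC)(CC)CC)C(C)C | intermediate
15 | triethyl{[(1R,2R,3R)-2-(dimethoxymethyl)-3-ethenyl-3-methyl-1-(propan-2-yl)cyclopentyl]oxy}silane (key-step product) | COC(OC)[C@@H]1[C@](C)(CC[C@@]1(O[Si](CC)(CC)CC)C(C)C)C=C | intermediate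
16 | 2-[(1R,2R,3R)-2-(dimethoxymethyl)-1-methyl-3-(propan-2-yl)-3-[(triethylsilyl)oxy]cyclopentyl]ethan-1-ol | COC(OC)[C@@H]1[C@](C)(CC[C@@]1(O[Si](CC)(CC)CC)C(C)C)CCO | intermediate
17 | 2-[(1R,2R,3R)-2-(dimethoxymethyl)-1-methyl-3-(propan-2-yl)-3-[(triethylsilyl)oxy]cyclopentyl]acetaldehyde | COC(OC)[C@@H]1[C@](C)(CC[C@@]1(O[Si](CC)(CC)CC)C(C)C)CC=O | intermediate
18 | 2-bromoallyltrimethylsilane, (2-bromoprop-2-en-1-yl)trimethylsilane | C=C(Br)C[Si](C)(C)C | starting material
19 | [3-(trimethylsilyl)prop-1-en-2-yl]lithium | [Li]C(=C)C[Si](C)(C)C | intermediate (not isolated)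
20 | 1-[(1R,2R,3R)-2-(dimethoxymethyl)-1-methyl-3-(propan-2-yl)-3-[(triethylsilyl)oxy]cyclopentyl]-3-[(trimethylsilyl)methyl]but-3-en-2-ol, C9 epimers | COC(OC)[C@@H]1[C@](C)(CC[C@@]1(O[Si](CC)(CC)CC)C(C)C)CC(O)C(=C)C[Si](C)(C)C | intermediate
21 | 1-[(1R,2R,3R)-2-(dimethoxymethyl)-1-methyl-3-(propan-2-yl)-3-[(triethylsilyl)oxy]cyclopentyl]-3-[(trimethylsilyl)methyl]but-3-en-2-one | COC(OC)[C@@H]1[C@](C)(CC[C@@]1(O[Si](CC)(CC)CC)C(C)C)CC(=O)C(=C)C[Si](C)(C)C | intermediate
22 | (2S)-1-[(1R,2R,3R)-2-(dimethoxymethyl)-1-methyl-3-(propan-2-yl)-3-[(triethylsilyl)oxy]cyclopentyl]-3-[(trimethylsilyl)methyl]but-3-en-2-ol | COC(OC)[C@@H]1[C@](C)(CC[C@@]1(O[Si](CC)(CC)CC)C(C)C)C[C@H](O)C(=C)C[Si](C)(C)C | intermediate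
23 | tert-butyldimethylsilyl ether of 22 (9S) | COC(OC)[C@@H]1[C@](C)(CC[C@@]1(O[Si](CC)(CC)CC)C(C)C)C[C@H](O[Si](C)(C)C(C)(C)C)C(=C)C[Si](C)(C)C | intermediate
24 | (1R,2R,5R)-2-{(2S)-2-[(tert-butyldimethylsilyl)oxy]-3-[(trimethylsilyl)methyl]but-3-en-1-yl}-2-methyl-5-(propan-2-yl)-5-[(triethylsilyl)oxy]cyclopentane-1-carbaldehyde | O=C[C@@H]1[C@](C)(CC[C@@]1(O[Si](CC)(CC)CC)C(C)C)C[C@H](O[Si](C)(C)C(C)(C)C)C(=C)C[Si](C)(C)C | intermediate
25 | (3R,3aS,4S,7S,8aR)-7-[(tert-butyldimethylsilyl)oxy]-8a-methyl-6-methylidene-3-(propan-2-yl)-3-[(triethylsilyl)oxy]decahydroazulen-4-ol | C=C1C[C@H](O)[C@@H]2[C@](C)(CC[C@@]2(O[Si](CC)(CC)CC)C(C)C)C[C@@H]1O[Si](C)(C)C(C)(C)C | intermediate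
26 | vanillic acid, 4-hydroxy-3-methoxybenzoic acid | COc1cc(C(=O)O)ccc1O | starting material
27 | tert-butyldimethylsilyl 4-[(tert-butyldimethylsilyl)oxy]-3-methoxybenzoate | COc1cc(C(=O)O[Si](C)(C)C(C)(C)C)ccc1O[Si](C)(C)C(C)(C)C | intermediate (not isolated)
28 | 4-[(tert-butyldimethylsilyl)oxy]-3-methoxybenzoic acid | COc1cc(C(=O)O)ccc1O[Si](C)(C)C(C)(C)C | intermediate
29 | 4-[(tert-butyldimethylsilyl)oxy]-3-methoxybenzoic 2,4,6-trichlorobenzoic anhydride | COc1cc(C(=O)OC(=O)c2c(Cl)cc(Cl)cc2Cl)ccc1O[Si](C)(C)C(C)(C)C | intermediate (not isolated)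
30 | (3R,3aS,4S,7S,8aR)-7-[(tert-butyldimethylsilyl)oxy]-8a-methyl-6-methylidene-3-(propan-2-yl)-3-[(triethylsilyl)oxy]decahydroazulen-4-yl 4-[(tert-butyldimethylsilyl)oxy]-3-methoxybenzoate | C=C1C[C@H](OC(=O)c2ccc(O[Si](C)(C)C(C)(C)C)c(OC)c2)[C@@H]2[C@](C)(CC[C@@]2(O[Si](CC)(CC)CC)C(C)C)C[C@@H]1O[Si](C)(C)C(C)(C)C | intermediate
31 | (3R,3aS,4S,7S,8aR)-3,7-dihydroxy-8a-methyl-6-methylidene-3-(propan-2-yl)decahydroazulen-4-yl 4-hydroxy-3-methoxybenzoate (4β,9α-dihydroxy-6α-vanilloyloxydauc-8(14)-ene) | C=C1C[C@H](OC(=O)c2ccc(O)c(OC)c2)[C@@H]2[C@](C)(CC[C@@]2(O)C(C)C)C[C@@H]1O | target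

Total step count: 18. Longest linear sequence: 17 steps (steps 1–15, 17 and 18, from 1); step 16 is a one-step side branch.

Steps most likely to fail

1. Step 7. The ring closure may discriminate poorly between the two faces at C5 or at C1, or methanol may capture the radical cation before the C1–C5 bond forms. The fallback sets out from 3 and returns at 15, and makes the same bond by two-electron chemistry. Piperidinium acetate (benzene, 60 °C) should condense the aldehyde enamine of 3 with the C1 ketone and dehydrate the aldol to (5R)-2-methyl-5-(propan-2-yl)-5-[(triethylsilyl)oxy]cyclopent-1-ene-1-carbaldehyde F1. Conjugate addition of (CH2=CH)2CuLi (Et2O, −78 °C) then builds quaternary C1 and, after protonation and base equilibration at C5, should give (1R,2R,5R)-2-ethenyl-2-methyl-5-(propan-2-yl)-5-[(triethylsilyl)oxy]cyclopentane-1-carbaldehyde F2. Acetalisation (HC(OMe)3, PPTS, MeOH) leads to 15. Face selection at C1 would then rest on the C4 substituents alone.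

2. Step 15. Protodesilylation of the allylsilane, already possible in step 14, may outrun the slow closure of the seven-membered ring. The fallback sets out from 23 and returns at 25: silicon is given up on purpose and the ring is closed by a type 2 carbonyl-ene reaction. CF3CO2H (CH2Cl2, 0 °C) should protodesilylate 23 to the isopropenyl acetal F3, and PPTS in wet acetone then frees the isopropenyl aldehyde F4. Me2AlCl (CH2Cl2, −78 °C) should close C6–C7 with transfer of a methyl hydrogen to oxygen, under the same conformational control at C6, to give 25.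

3. Step 4. The silyl triflate may ionise the tertiary allylic C4–O bond of the enol ether once it has formed, or deprotonation at the neopentyl-like C5 may be too slow. The fallback sets out from 5 and returns at 7, and makes the enol ether by a syn-elimination that needs no Lewis acid in the presence of the product. PhSeH with BF3·OEt2 (CH2Cl2, −40 °C) should exchange one methoxy group for phenylseleno to give the O,Se-acetal F5. NaIO4 (NaHCO3, aqueous MeOH) oxidises it to the selenoxide F6, which should eliminate at room temperature to 7.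

Further compounds
F1 | step 7 | (5R)-2-methyl-5-(propan-2-yl)-5-[(triethylsilyl)oxy]cyclopent-1-ene-1-carbaldehyde | O=CC1=C(C)CC[C@@]1(O[Si](CC)(CC)CC)C(C)C
F2 | step 7 | (1R,2R,5R)-2-ethenyl-2-methyl-5-(propan-2-yl)-5-[(triethylsilyl)oxy]cyclopentane-1-carbaldehyde | O=C[C@@H]1[C@](C)(CC[C@@]1(O[Si](CC)(CC)CC)C(C)C)C=C
F3 | step 15 | isopropenyl acetal, tert-butyl{[(2S)-1-[(1R,2R,3R)-2-(dimethoxymethyl)-1-methyl-3-(propan-2-yl)-3-[(triethylsilyl)oxy]cyclopentyl]-3-methylbut-3-en-2-yl]oxy}dimethylsilane | COC(OC)[C@@H]1[C@](C)(CC[C@@]1(O[Si](CC)(CC)CC)C(C)C)C[C@H](O[Si](C)(C)C(C)(C)C)C(C)=C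
F4 | step 15 | isopropenyl aldehyde, (1R,2R,5R)-2-{(2S)-2-[(tert-butyldimethylsilyl)oxy]-3-methylbut-3-en-1-yl}-2-methyl-5-(propan-2-yl)-5-[(triethylsilyl)oxy]cyclopentane-1-carbaldehyde | O=C[C@@H]1[C@](C)(CC[C@@]1(O[Si](CC)(CC)CC)C(C)C)C[C@H](O[Si](C)(C)C(C)(C)C)C(C)=C
F5 | step 4 | O,Se-acetal, (5S)-7-methoxy-7-(phenylselanyl)-5-(propan-2-yl)-5-[(triethylsilyl)oxy]heptan-2-ol, epimers at C2 and C7 | CC(O)CC[C@@](CC(OC)[Se]c1ccccc1)(O[Si](CC)(CC)CC)C(C)C
F6 | step 4 | selenoxide of F5, (5S)-7-methoxy-7-(phenylseleninyl)-5-(propan-2-yl)-5-[(triethylsilyl)oxy]heptan-2-ol, mixture of stereoisomers | CC(O)CC[C@@](CC(OC)[Se](=O)c1ccccc1)(O[Si](CC)(CC)CC)C(C)C
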